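**Plan**

Locants: ring A is the 6,7-disubstituted coumarin (unprimed), ring B the 8'-linked coumarin (primed), ring C the 3''-oxy coumarin (double primed).
Cuts, in order: both O–CH3 masks; ring C at C3''–C4'' and O1''–C2''; O7–CH2; rings A and B each at O1–C2 and C2–C3; last the biaryl bond C6–C8'.
Enabling feature: C2 of ring A sits between phenolic O1 (on C8a) and the C3=C4 unit on the adjacent C4a. C2' of ring B sits likewise between O1' and C3'=C4', so each pyranone is a 2-vinylphenol plus one CO.
Forward: two salicylaldehydes are joined at C6–C8', both CHO groups become vinyl groups, and the pyranones of A and B close together. O7 is then freed and ring C is built on it last.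
Stereochemistry: none to set; the target has no stereocentre and its biaryl axis is left uncontrolled.

Key step: step 9

Assumption: the target SMILES carries no axial descriptor, so the tri-ortho-substituted C6–C8' axis is treated as unspecified (racemic if it proves configurationally stable).
Remark: in the other twofold steps the two sites react independently and in no fixed order, so their half-reacted forms are not numbered. Only the monocoumarin expected to form first in the key step gets a number.

**Step 1**
Reactants: 1 2,4-dihydroxybenzaldehyde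
Product: 2 4-(benzyloxy)-2-hydroxybenzaldehyde
Conditions: BnBr (1.05 equiv), NaHCO3, MeCN, reflux
Reagents that add atoms: benzyl bromide, BrCc1ccccc1
Why: Williamson etherification; the 2-OH is locked in a hydrogen bond to the formyl group and is the weaker acid, so the mild base ionises and benzylates only the 4-OH.

**Step 2**
Reactants: 2 4-(benzyloxy)-2-hydroxybenzaldehyde
Product: 3 4-(benzyloxy)-5-bromo-2-hydroxybenzaldehyde
Conditions: NBS, MeCN, 0 °C to rt, dark
Reagents that add atoms: N-bromosuccinimide, O=C1CCC(=O)N1Br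
Why: Electrophilic aromatic bromination should go to C5, para to the free OH and ortho to OBn, because the only other activated site, C3, is squeezed between two oxygen substituents.

**Step 3**
Reactants: 3 4-(benzyloxy)-5-bromo-2-hydroxybenzaldehyde
Product: 4 4-(benzyloxy)-5-bromo-2-(methoxymethoxy)benzaldehyde
Conditions: MOMCl, iPr2NEt, CH2Cl2, 0 °C to rt
Reagents that add atoms: chloromethyl methyl ether, COCCl
Why: O-Alkylation of the phenol with an α-chloro ether gives the MOM acetal, which keeps an acidic, chelating salicylaldehyde OH out of the cross-coupling and is removed together with the partner's MOM group in step 7.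

**Step 4**
Reactants: 5 2-hydroxy-4-methoxybenzaldehyde
Product: 6 4-methoxy-2-(methoxymethoxy)benzaldehyde
Conditions: MOMCl, iPr2NEt, CH2Cl2, 0 °C to rt
Reagents that add atoms: chloromethyl methyl ether, COCCl
Why: The same MOM acetal formation; here the OCH2OCH3 group also serves as the stronger of the two directing groups for the lithiation in step 5.

**Step 5**
Reactants: 6 4-methoxy-2-(methoxymethoxy)benzaldehyde
Product: 9 4-methoxy-2-(methoxymethoxy)-3-(4,4,5,5-tetramethyl-1,3,2-dioxaborolan-2-yl)benzaldehyde, via lithium amino alkoxide 7 (not isolated), via aryllithium 8 (not isolated)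
Conditions: 1-methylpiperazine, n-BuLi, THF, −20 °C, then 6; n-BuLi (2 equiv), −20 to 0 °C; iPrOBpin, −78 °C to rt; aq NH4Cl
Reagents that add atoms: 2-isopropoxy-4,4,5,5-tetramethyl-1,3,2-dioxaborolane, CC(C)OB1OC(C)(C)C(C)(C)O1
Why: Directed ortho-lithiation with transient aldehyde protection: lithium 4-methylpiperazin-1-ide adds to the formyl group to give the weakly directing α-amino alkoxide 7, n-BuLi then removes the most acidic ring proton at C3 between OMOM and OMe (8), the borate ester traps the aryllithium, and the mild aqueous work-up collapses the hemiaminal back to the aldehyde.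

**Step 6**
Reactants: 4 4-(benzyloxy)-5-bromo-2-(methoxymethoxy)benzaldehyde; 9 4-methoxy-2-(methoxymethoxy)-3-(4,4,5,5-tetramethyl-1,3,2-dioxaborolan-2-yl)benzaldehyde
Product: 10 6-(benzyloxy)-6'-methoxy-2',4-bis(methoxymethoxy)-[1,1'-biphenyl]-3,3'-dicarbaldehyde
Conditions: Pd(OAc)2 (5 mol %), SPhos (2-dicyclohexylphosphino-2',6'-dimethoxybiphenyl, 10 mol %), K3PO4, toluene/H2O, 90 °C
Reagents that add atoms: none
Why: Suzuki–Miyaura coupling forms C6–C8'; the bulky electron-rich biarylphosphine is the standard answer to tri-ortho-substituted biaryls and should keep coupling ahead of protodeboronation, while the formyl groups, MOM acetals and benzyl ether tolerate aqueous K3PO4.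

**Step 7**
Reactants: 10 6-(benzyloxy)-6'-methoxy-2',4-bis(methoxymethoxy)-[1,1'-biphenyl]-3,3'-dicarbaldehyde
Product: 11 6-(benzyloxy)-2',4-dihydroxy-6'-methoxy-[1,1'-biphenyl]-3,3'-dicarbaldehyde
Conditions: conc. HCl (cat.), MeOH/THF, 50 °C
Reagents that add atoms: none
Why: Acid-catalysed transacetalisation to methanol strips both MOM groups while the benzyl and methyl ethers stay, and the step is placed here so that no acid ever meets the electron-rich styrenes made next.

**Step 8**
Reactants: 11 6-(benzyloxy)-2',4-dihydroxy-6'-methoxy-[1,1'-biphenyl]-3,3'-dicarbaldehyde; 12 methyltriphenylphosphonium bromide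
Product: 13 5-(benzyloxy)-4-(2-hydroxy-6-methoxy-3-vinylphenyl)-2-vinylphenol
Conditions: 12 (6 equiv), KOtBu (5.8 equiv), THF, 0 °C to rt; aq NH4Cl; product kept cold and used at once
Reagents that add atoms: methyltriphenylphosphonium bromide (12), C[P+](c1ccccc1)(c1ccccc1)c1ccccc1.[Br-]
Why: Twofold Wittig methylenation; the first two equivalents of ylide only form the phenoxides and the excess converts both formyl groups into vinyl groups, as is routine for the unprotected conversion of salicylaldehydes into 2-vinylphenols.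

**Step 9**
Reactants: 13 5-(benzyloxy)-4-(2-hydroxy-6-methoxy-3-vinylphenyl)-2-vinylphenol; 14 carbon monoxide (two equivalents)
Product: 16 7-(benzyloxy)-6-(7-methoxy-2-oxo-2H-chromen-8-yl)-2H-chromen-2-one, via ring A monocoumarin 15 (not isolated)
Conditions: Pd(OAc)2 (10 mol %), 1,4-benzoquinone (3 equiv), CO (7 bar), MeCN, 100 °C
Reagents that add atoms: carbon monoxide (14), [C-]#[O+]
Why: Each phenoxide binds divalent palladium and takes up CO to give an aryloxycarbonylpalladium unit, whose acyl carbon is passed to the terminal vinyl carbon (C2–C3, C2'–C3') while palladium moves to the benzylic carbon, and β-hydride elimination then leaves the C3=C4 (C3'=C4') double bond; the other conceivable order, phenoxide-directed palladation of the terminal vinyl C–H, CO insertion and acyl–oxygen reductive elimination, makes the same bonds. Benzoquinone returns the zerovalent palladium to the divalent state, so one molecule of 13 uses two CO and two benzoquinone. The closest known reaction type is the Pd(OAc)2-catalysed oxidative cyclocarbonylation of 2-vinylphenols to coumarins, run here at two sites in one flask. Both pyranones close in the 6-endo sense on their vinyl groups, ring A at the open phenol probably first (15) and ring B at the phenol flanked by the aryl group second. No stereocentre arises. The step needs six-ring lactone formation to beat five-ring closure to a 3-methylenebenzofuranone and direct oxypalladation to a benzofuran, which the unsubstituted terminal CH2 as the easier site of C–C bond formation, the conjugated aromatic product and the CO pressure should secure, and site selectivity is built in because 13 has just two free OH groups, each ortho to a vinyl group, with O7 and O7' held as benzyl and methyl ethers.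

**Step 10**
Reactants: 16 7-(benzyloxy)-6-(7-methoxy-2-oxo-2H-chromen-8-yl)-2H-chromen-2-one
Product: 17 7-hydroxy-6-(7-methoxy-2-oxo-2H-chromen-8-yl)-2H-chromen-2-one
Conditions: BCl3 (4 equiv), pentamethylbenzene, CH2Cl2, −78 °C; then H2O
Reagents that add atoms: none
Why: Lewis-acid debenzylation with a non-basic cation scavenger; BCl3 ionises the benzyl–oxygen bond at low temperature, pentamethylbenzene takes up the benzyl cation by Friedel–Crafts alkylation, and the aryl methyl ether and the C3=C4 bonds, which hydrogenolysis could touch, remain.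

**Step 11**
Reactants: 17 7-hydroxy-6-(7-methoxy-2-oxo-2H-chromen-8-yl)-2H-chromen-2-one
Product: 18 tert-butyl 2-{[6-(7-methoxy-2-oxo-2H-chromen-8-yl)-2-oxo-2H-chromen-7-yl]oxy}acetate
Conditions: BrCH2CO2tBu, K2CO3, DMF, rt
Reagents that add atoms: tert-butyl bromoacetate, CC(C)(C)OC(=O)CBr
Why: Williamson etherification of the acidic 7-hydroxycoumarin OH with an activated primary bromide, under dry carbonate conditions that do not open the lactones.

**Step 12**
Reactants: 18 tert-butyl 2-{[6-(7-methoxy-2-oxo-2H-chromen-8-yl)-2-oxo-2H-chromen-7-yl]oxy}acetate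
Product: 19 2-{[6-(7-methoxy-2-oxo-2H-chromen-8-yl)-2-oxo-2H-chromen-7-yl]oxy}acetic acid
Conditions: TFA, CH2Cl2, rt
Reagents that add atoms: none
Why: Acidolysis of the tert-butyl ester (E1 loss of isobutene) frees the acid without the aqueous base that would open the two lactone rings.

**Step 13**
Reactants: 19 2-{[6-(7-methoxy-2-oxo-2H-chromen-8-yl)-2-oxo-2H-chromen-7-yl]oxy}acetic acid; 5 2-hydroxy-4-methoxybenzaldehyde
Product: 22 7-methoxy-3-{[6-(7-methoxy-2-oxo-2H-chromen-8-yl)-2-oxo-2H-chromen-7-yl]oxy}-2H-chromen-2-one, via mixed anhydride 20 (not isolated), via aryl ester 21 (not isolated)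
Conditions: Ac2O, Et3N, 120 °C
Reagents that add atoms: none
Why: Perkin-type coumarin synthesis; Ac2O turns 19 into the mixed anhydride 20, which acylates the phenol of 5 to give 21, and amine-mediated intramolecular aldol condensation of the activated OCH2 group onto the formyl group with loss of water closes ring C (O1''–C2'' and C3''–C4''), the standard way to 3-aryloxycoumarins.

**Step 14**
Reactants: 22 7-methoxy-3-{[6-(7-methoxy-2-oxo-2H-chromen-8-yl)-2-oxo-2H-chromen-7-yl]oxy}-2H-chromen-2-one
Product: 23 7-hydroxy-3-{[6-(7-hydroxy-2-oxo-2H-chromen-8-yl)-2-oxo-2H-chromen-7-yl]oxy}-2H-chromen-2-one (CNP0215289.0)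
Conditions: BBr3 (8 equiv), CH2Cl2, −78 °C to rt; then H2O
Reagents that add atoms: none
Why: Lewis-acid ether cleavage; BBr3 binds each methoxy oxygen and bromide attacks the methyl carbon (SN2), whereas the O7–C3'' ether offers only sp2 carbons and the lactones survive, so only the two methyl groups should be lost.

**Compound list**

1 | 2,4-dihydroxybenzaldehyde | O=Cc1ccc(O)cc1O | starting material
2 | 4-(benzyloxy)-2-hydroxybenzaldehyde | O=Cc1ccc(OCc2ccccc2)cc1O | intermediate
3 | 4-(benzyloxy)-5-bromo-2-hydroxybenzaldehyde | O=Cc1cc(Br)c(OCc2ccccc2)cc1O | intermediate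
4 | 4-(benzyloxy)-5-bromo-2-(methoxymethoxy)benzaldehyde | COCOc1cc(OCc2ccccc2)c(Br)cc1C=O | intermediate
5 | 2-hydroxy-4-methoxybenzaldehyde | COc1ccc(C=O)c(O)c1 | starting material
6 | 4-methoxy-2-(methoxymethoxy)benzaldehyde | COCOc1cc(OC)ccc1C=O | intermediate
7 | lithium [4-methoxy-2-(methoxymethoxy)phenyl](4-methylpiperazin-1-yl)methanolate (racemic) | [Li]OC(N1CCN(C)CC1)c1ccc(OC)cc1OCOC | intermediate
8 | lithium [3-lithio-4-methoxy-2-(methoxymethoxy)phenyl](4-methylpiperazin-1-yl)methanolate (racemic) | [Li]OC(N1CCN(C)CC1)c1ccc(OC)c([Li])c1OCOC | intermediate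
9 | 4-methoxy-2-(methoxymethoxy)-3-(4,4,5,5-tetramethyl-1,3,2-dioxaborolan-2-yl)benzaldehyde | COCOc1c(C=O)ccc(OC)c1B1OC(C)(C)C(C)(C)O1 | intermediate
10 | 6-(benzyloxy)-6'-methoxy-2',4-bis(methoxymethoxy)-[1,1'-biphenyl]-3,3'-dicarbaldehyde | COCOc1cc(OCc2ccccc2)c(cc1C=O)-c1c(OC)ccc(C=O)c1OCOC | intermediate
11 | 6-(benzyloxy)-2',4-dihydroxy-6'-methoxy-[1,1'-biphenyl]-3,3'-dicarbaldehyde | O=Cc1cc(-c2c(OC)ccc(C=O)c2O)c(OCc2ccccc2)cc1O | intermediate
12 | methyltriphenylphosphonium bromide | C[P+](c1ccccc1)(c1ccccc1)c1ccccc1.[Br-] | starting material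
13 | 5-(benzyloxy)-4-(2-hydroxy-6-methoxy-3-vinylphenyl)-2-vinylphenol | C=Cc1cc(-c2c(OC)ccc(C=C)c2O)c(OCc2ccccc2)cc1O | intermediate
14 | carbon monoxide | [C-]#[O+] | starting material
15 | 7-(benzyloxy)-6-(2-hydroxy-6-methoxy-3-vinylphenyl)-2H-chromen-2-one | C=Cc1ccc(OC)c(c1O)-c1cc2ccc(=O)oc2cc1OCc1ccccc1 | intermediate
16 | 7-(benzyloxy)-6-(7-methoxy-2-oxo-2H-chromen-8-yl)-2H-chromen-2-one | COc1ccc2ccc(=O)oc2c1-c1cc2ccc(=O)oc2cc1OCc1ccccc1 | intermediate
17 | 7-hydroxy-6-(7-methoxy-2-oxo-2H-chromen-8-yl)-2H-chromen-2-one | COc1ccc2ccc(=O)oc2c1-c1cc2ccc(=O)oc2cc1O | intermediate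
18 | tert-butyl 2-{[6-(7-methoxy-2-oxo-2H-chromen-8-yl)-2-oxo-2H-chromen-7-yl]oxy}acetate | COc1ccc2ccc(=O)oc2c1-c1cc2ccc(=O)oc2cc1OCC(=O)OC(C)(C)C | intermediate
19 | 2-{[6-(7-methoxy-2-oxo-2H-chromen-8-yl)-2-oxo-2H-chromen-7-yl]oxy}acetic acid | COc1ccc2ccc(=O)oc2c1-c1cc2ccc(=O)oc2cc1OCC(=O)O | intermediate
20 | acetic 2-{[6-(7-methoxy-2-oxo-2H-chromen-8-yl)-2-oxo-2H-chromen-7-yl]oxy}acetic anhydride | COc1ccc2ccc(=O)oc2c1-c1cc2ccc(=O)oc2cc1OCC(=O)OC(C)=O | intermediate
21 | 2-formyl-5-methoxyphenyl 2-{[6-(7-methoxy-2-oxo-2H-chromen-8-yl)-2-oxo-2H-chromen-7-yl]oxy}acetate | COc1ccc2ccc(=O)oc2c1-c1cc2ccc(=O)oc2cc1OCC(=O)Oc1cc(OC)ccc1C=O | intermediate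
22 | 7-methoxy-3-{[6-(7-methoxy-2-oxo-2H-chromen-8-yl)-2-oxo-2H-chromen-7-yl]oxy}-2H-chromen-2-one | COc1ccc2ccc(=O)oc2c1-c1cc2ccc(=O)oc2cc1Oc1cc2ccc(OC)cc2oc1=O | intermediate
23 | 7-hydroxy-3-{[6-(7-hydroxy-2-oxo-2H-chromen-8-yl)-2-oxo-2H-chromen-7-yl]oxy}-2H-chromen-2-one (CNP0215289.0) | O=c1ccc2cc(-c3c(O)ccc4ccc(=O)oc34)c(Oc3cc4ccc(O)cc4oc3=O)cc2o1 | target

**Step count and risks**

Total step count: 14.
Longest linear sequence: 12 (steps 1–3, then 6–14).

**Step 9 (twofold cyclocarbonylation).**
- What may go wrong: the second carbonylation may stall at the crowded ring B phenol. The electron-rich styrenes may oligomerise under heat or palladium, and five-ring closure may compete.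
- Fallback: it sets out from 11 and comes back at 16, so it needs neither step 8 nor CO.
- Twofold Wittig olefination of 11 with ethyl (triphenylphosphoranylidene)acetate gives diethyl (2E,2'E)-3,3'-[6-(benzyloxy)-2',4-dihydroxy-6'-methoxy-[1,1'-biphenyl]-3,3'-diyl]bis(prop-2-enoate) F1.
- Heating F1 in N,N-diethylaniline at reflux isomerises both double bonds and lactonises both hydroxy esters with loss of ethanol, which gives 16.

**Step 6 (hindered Suzuki coupling).**
- What may go wrong: protodeboronation of the boronate, which carries two ortho alkoxy groups, may outrun the slow transmetalation needed for a tri-ortho-substituted biaryl.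
- Fallback: it sets out from 6 and 4 and comes back at 10, with the polarity of the partners reversed.
- Compound 6 is taken through 7 and 8 as in step 5 but quenched with I2, which gives 3-iodo-4-methoxy-2-(methoxymethoxy)benzaldehyde F2.
- Bromide 4 undergoes Miyaura borylation (B2pin2, PdCl2(dppf), KOAc, dioxane, 90 °C) to 4-(benzyloxy)-2-(methoxymethoxy)-5-(4,4,5,5-tetramethyl-1,3,2-dioxaborolan-2-yl)benzaldehyde F3. Its boron has a single ortho substituent and should be far less prone to protolysis.
- Coupling of F2 with F3 under Pd(OAc)2/SPhos/K3PO4 gives 10.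

**Step 13 (Perkin closure of ring C).**
- What may go wrong: 5 may be consumed by O-acetylation and by its own Perkin reaction with acetic anhydride. Enolisation of the hindered aryloxyacetyl unit may also be slow.
- Fallback: it sets out from 17 and comes back at 22. It forms the O7–C3'' bond on a finished ring C and bypasses steps 11 and 12.
- Commercial 7-methoxycoumarin is brominated by addition and elimination (Br2, CH2Cl2, then Et3N) to 3-bromo-7-methoxy-2H-chromen-2-one F4.
- Phenol 17 is then joined to F4 by an Ullmann-type coupling of a vinyl bromide with a phenol (CuI, N,N-dimethylglycine, Cs2CO3, dioxane, 100 °C), which gives 22.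

**Further compounds**

F1 | step 9 | diethyl (2E,2'E)-3,3'-[6-(benzyloxy)-2',4-dihydroxy-6'-methoxy-[1,1'-biphenyl]-3,3'-diyl]bis(prop-2-enoate) | CCOC(=O)/C=C/c1cc(-c2c(OC)ccc(/C=C/C(=O)OCC)c2O)c(OCc2ccccc2)cc1O
F2 | step 6 | 3-iodo-4-methoxy-2-(methoxymethoxy)benzaldehyde | COCOc1c(C=O)ccc(OC)c1I
F3 | step 6 | 4-(benzyloxy)-2-(methoxymethoxy)-5-(4,4,5,5-tetramethyl-1,3,2-dioxaborolan-2-yl)benzaldehyde | COCOc1cc(OCc2ccccc2)c(cc1C=O)B1OC(C)(C)C(C)(C)O1
F4 | step 13 | 3-bromo-7-methoxy-2H-chromen-2-one | COc1ccc2cc(Br)c(=O)oc2c1
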